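Compare how fast D leaves with how fast J arrives, and treat L as a correction to the catalyst.

in all of them: Z 5 mol%; L 0.27 mM

|  | D | temperature | remark | time |
|---|---|---|---|---|
| north | 0.026 M | 96 °C | run made earlier |  |
| south-west | 0.11 M | 121 °C | run made earlier |  |
| larch | 0.053 M | 100 °C |  | 8.0 min |
| elm | 0.053 M | 130 °C |  | 8.0 min |
| birch | 0.053 M | 115 °C |  | 8.0 min |
| ash | 0.053 M | 85 °C |  | 8.0 min |

north run (percent of the D charged)

| time / min | J / % | D / % |
|---|---|---|
| 0.833 | 0.4 | 85.9 |
| 2.50 | 1.4 | 63.3 |
| 4.00 | 3.9 | 48.1 |
| 6.00 | 7.6 | 33.2 |

south-west run (percent of the D charged)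

| time / s | J / % | D / % |
|---|---|---|
| 30.0 | 5.7 | 49.2 |
| 60.0 | 17.2 | 24.9 |
| 120 | 42.2 | 6.4 |

(scatter of a reading: 0.3 percentage points)

- the earlier runs were read with a standard deviation of 0.3 percentage points

* the flask with the highest amount of J, in percent of the D charged ("all alike" if they lie within 1.5 percentage points) (larch / elm / birch / ash / all alike)
* final J, as a percentage of the D charged, in larch
* final J, as a percentage of the D charged, in elm
* final J, as a percentage of the D charged, in birch
* final J, as a percentage of the D charged, in ash

Take the first clock, τD, as one over the rate constant of D's first-order fall. That constant reads 0.184 /min in north and 1.36 /min in south-west, so its activation energy reads 96.8 kJ/mol.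

Take the second clock, τJ, from the balance: what is neither D nor J sits in an unseen form, and J's late rise divided by that share gives its rate. Both runs changed temperature and catalyst together, so treat this step as pseudo-first-order, with a rate constant proportional to the working catalyst. My own assumption is that each L removes one Z, which leaves cZ minus cL: 1.03 mM in north and 5.23 mM in south-west. Per unit of working catalyst the rate constant reads 33.5 /M/min and 87.5 /M/min, an activation energy of 46.4 kJ/mol, and τJ is one over this constant times the working catalyst.

By my assumption the four flasks hold 2.38 mM of working catalyst. In ash, τD is 14.3 min and τJ is 20.0 min. Their ratio τJ/τD, the lag ratio ρ, is 1.39.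

Running the two steps in sequence, I expect 33.1% in larch, 88.6% in elm, 67.5% in birch and 8.19% in ash.

The forecast, “leaning towards face value”, gave 26%, 94%, 73% and 6% in the same order, with elm highest. Mine stand lower in elm and birch, and higher in larch.

The flasks give 31.7%, 87.5%, 65.8% and 7.63%, and elm is highest.

    D → E (k = 0.00430 /s, Ea = 98.0 kJ/mol)
    Z + E → Z + J (k = 0.620 /M/s, Ea = 47.0 kJ/mol)
    Z + L → G (k = 470 /M/s, Ea = 54.0 kJ/mol)
    (constants at 100 °C)

The forecast stands 7.2 points above birch and 5.7 points below larch. Now carry ρ to the neighbour, ash run at 60 °C. The two energies scale it to 0.392, with τD 164 min and τJ 64.3 min. Both are longer than the run, so use the early form, t² over twice the product of the clocks, which gives 0.303% J. After 8.00 min that flask holds 0.253% J, with 4.29% as E and 95.5% as D.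

The data are calculated on assumed constants, noise included.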